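**Retrosynthetic overview**
- The 4-methylfuran-2(5H)-one and its C15 carbinol are assembled last, in one pot, from three pieces: a 13E-labdenal (C15 aldehyde), diazoacetone (C5', C4', 4'-Me) and diethylphosphonoacetic acid (O1', C2', C3'). Bonds formed: O1'–C5' (carbene O–H insertion), C5'–C15 (aldol capture of the enol), C3'=C4' (intramolecular HWE).
- Enabling feature: ring atom C5' is a CH flanked by the lactone oxygen O1', the methyl-bearing sp2 carbon C4' and the C15 carbinol. It is the α-carbon of a masked α-acyloxy-β-hydroxy methyl ketone, and C3'=C4' conjugated to C2'=O is an olefination retron, so C5' can be a carbene carbon placed between an acid O–H and an aldehyde C=O.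
- The enal comes from the chiral-pool labdane larixol, which supplies C1–C15, the trans-decalin, C5/C9/C10 and the 6α-OH. The 8(17)-ene becomes 8α-OH/8β-Me (α-epoxidation, hydride opening); the tertiary 13-OH/14-ene becomes the 13E-alkene with oxygen at C15 (Pd(II) 1,3-acetoxy shift); MnO2 and silylation follow.
- Ring order: rings A/B are bought intact; the only ring formed is the butenolide (step 9); desilylation ends the route.

Key step: step 9

Numbering: labdane numbering for C1–C15; primed locants (O1', C2'–C5') for the furanone ring.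
Assumption: larixol is taken as a purchasable larch-resin diterpene. The enantiomer of the phosphoric acid TRIP that delivers 15S,5'S is the one used; the sense is checked on a model enal.

**Step 1**
Reactants: 1 larixol
Product: 2 8α,17-epoxylarixol
Conditions: mCPBA (1.05 equiv), NaHCO3, CH2Cl2, 0 °C
Reagents that add atoms: m-chloroperbenzoic acid, OOC(=O)c1cccc(Cl)c1
Why: Prilezhaev epoxidation should take the 1,1-disubstituted 8(17)-alkene far faster than the monosubstituted vinyl group, and the peracid should approach from the α face (equatorial trajectory, helped by hydrogen bonding to the 6α-OH) because the axial C10 methyl screens the β face, which places the new C8–O bond α.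

**Step 2**
Reactants: 2 8α,17-epoxylarixol
Product: 3 (13S)-labd-14-ene-6α,8α,13-triol
Conditions: LiAlH4, THF, 0 °C → rt; aqueous work-up
Reagents that add atoms: none
Why: SN2 hydride opening of the 2,2-disubstituted epoxide should occur at the unhindered CH2, turning it into the 8β-methyl and leaving the step-1 oxygen on C8 as the 8α tertiary alcohol.

**Step 3**
Reactants: 3 (13S)-labd-14-ene-6α,8α,13-triol
Product: 4 (13S)-labd-14-ene-6α,8α,13-triyl triacetate
Conditions: AcCl, PhNMe2, CH2Cl2, 0 °C → rt
Reagents that add atoms: acetyl chloride, CC(=O)Cl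
Why: O-acylation with acetyl chloride and N,N-dimethylaniline is the standard way to acetylate tertiary labdane alcohols without ionising them, and it touches no stereocentre.

**Step 4**
Reactants: 4 (13S)-labd-14-ene-6α,8α,13-triyl triacetate
Product: 5 (13E)-labd-13-ene-6α,8α,15-triyl triacetate
Conditions: PdCl2(MeCN)2 (5 mol%), THF, rt
Reagents that add atoms: none
Why: The Pd(II)-catalysed 1,3-acetoxy shift (Overman-type cyclisation-induced [3,3] rearrangement) should move only the allylic acetate to the primary terminus, since the trisubstituted alkene is the thermodynamic isomer, and a chair-like acetoxonium intermediate carrying the C12 chain equatorial should favour the 13E alkene (minor 13Z isomer to be removed by chromatography at 6).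

**Step 5**
Reactants: 5 (13E)-labd-13-ene-6α,8α,15-triyl triacetate
Product: 6 (13E)-labd-13-ene-6α,8α,15-triol
Conditions: LiAlH4, THF, 0 °C → reflux; aqueous work-up
Reagents that add atoms: none
Why: Hydride reduction of the three esters should free the primary, the hindered secondary and the tertiary hydroxyl in one operation without touching the isolated trisubstituted alkene or any stereocentre.

**Step 6**
Reactants: 6 (13E)-labd-13-ene-6α,8α,15-triol
Product: 7 (13E)-6α,8α-dihydroxylabd-13-en-15-al
Conditions: activated MnO2, CH2Cl2, rt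
Reagents that add atoms: none
Why: Manganese dioxide oxidation is selective for the allylic primary alcohol, so the saturated 6α-OH and the tertiary 8α-OH should stay untouched and the 13E geometry should be kept.

**Step 7**
Reactants: 7 (13E)-6α,8α-dihydroxylabd-13-en-15-al
Product: 8 (13E)-6α,8α-bis(triethylsilyloxy)labd-13-en-15-al
Conditions: TESOTf, 2,6-lutidine, CH2Cl2, −78 → −20 °C
Reagents that add atoms: triethylsilyl trifluoromethanesulfonate, CC[Si](CC)(CC)OS(=O)(=O)C(F)(F)F
Why: Silyl triflate/2,6-lutidine silylation should cap the secondary and the hindered tertiary hydroxyl so that neither can intercept the carbene in step 9, and at low temperature the weakly basic lutidine should not enolise the enal.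

**Step 8**
Reactants: 9 pentane-2,4-dione
Product: 11 diazoacetone (1-diazopropan-2-one), via 3-diazopentane-2,4-dione 10 (not isolated)
Conditions: p-ABSA, Et3N, MeCN, 0 °C → rt; then aq. KOH, 0 °C; extracted into CH2Cl2 and used as a dried solution
Reagents that add atoms: 4-acetamidobenzenesulfonyl azide, CC(=O)Nc1ccc(cc1)S(=O)(=O)N=[N+]=[N-]
Why: Regitz diazo transfer to the activated methylene followed by retro-Claisen deacetylation with hydroxide is the classical entry to acceptor-only diazo ketones.

**Step 9**
Reactants: 8 (13E)-6α,8α-bis(triethylsilyloxy)labd-13-en-15-al; 11 diazoacetone; 12 diethylphosphonoacetic acid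
Product: 15 6α,8α-bis-O-triethylsilyl derivative of the target, via Z-enol ester 13 (not isolated), via syn-aldol phosphonate 14 (not isolated)
Conditions: 8, 12 (1.5 equiv), Rh2(OAc)4 (2 mol%), TRIP (10 mol%, enantiomer selected for the 15S alcohol), 4 Å MS, CH2Cl2, −20 °C, 11 (1.5 equiv) added over 2 h; then LiCl, iPr2NEt, MeCN, 0 °C → rt
Reagents that add atoms: none
Why: Proposed new method: Rh2(OAc)4 should turn 11 into an acceptor carbene whose carbon (future C5') is attacked by the carboxyl oxygen of 12 (O1'–C5' bond), giving a protic oxonium ylide that relaxes to Z-enol 13, held by an O–H···O=P hydrogen bond; before the 1,2-proton shift that would end in plain O–H insertion, 13 should add through C5' to the phosphoric-acid-activated aldehyde of 8 (C5'–C15 bond, aldol 14), and on addition of LiCl/iPr2NEt the phosphonate carbanion should close onto the C4' ketone and expel diethyl phosphate (C3'=C4' bond). The closest known reaction types are the Rh(II)/Brønsted acid three-component trapping of alcohol- and acid-derived oxonium ylides by aldehydes and imines, and butenolide formation by intramolecular Horner–Wadsworth–Emmons reaction of α-(phosphonoacetoxy) ketones; new is their union using an acceptor-only diazo ketone and a β,β-disubstituted enal. The only ring closed is the furanone, by 5-exo-trig addition of the C3' carbanion to the ketone followed by syn-elimination. C15 and C5' are both set in the aldol event: the Z-enol reacting through a cyclic, doubly hydrogen-bonded transition state on the phosphate should give the syn (threo) pair, and the phosphate enantiomer should fix the absolute sense as 15S,5'S, the remote decalin centres exerting no influence. The step needs the carbene to choose the acid O–H (the 6- and 8-hydroxyls are silylated, the acid is in excess, the diazo ketone is added slowly), capture of 13 faster than its tautomerisation (low temperature, acid co-catalyst, sieves), and olefination before acyl migration to the C15 hydroxyl or retro-aldol (mild Masamune–Roush base at 0 °C).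

**Step 10**
Reactants: 15 6α,8α-bis-O-triethylsilyl derivative of the target
Product: 16 target, (5S)-5-[(1S,2E)-1-hydroxy-5-[(1R,2R,4S,4aS,8aS)-2,4-dihydroxy-2,5,5,8a-tetramethyldecahydronaphthalen-1-yl]-3-methylpent-2-en-1-yl]-4-methylfuran-2(5H)-one
Conditions: HF·pyridine, pyridine, THF, 0 °C → rt
Reagents that add atoms: none
Why: Buffered fluoride desilylation should cleave both triethylsilyl ethers under conditions that neither epimerise C5' of the butenolide nor ionise the C15 allylic alcohol.

**Compound list**
1 | larixol, (13S)-labda-8(17),14-diene-6α,13-diol | C=C[C@@](C)(O)CC[C@@H]1[C@@]2(C)CCCC(C)(C)[C@@H]2[C@@H](O)CC1=C | starting material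
2 | 8α,17-epoxylarixol, (13S)-8α,17-epoxylabd-14-ene-6α,13-diol (epoxide oxygen α, CH2 β) | C=C[C@@](C)(O)CC[C@@H]1[C@@]2(C)CCCC(C)(C)[C@@H]2[C@@H](O)C[C@@]1(C3)O3 | intermediate
3 | (13S)-labd-14-ene-6α,8α,13-triol | C=C[C@@](C)(O)CC[C@@H]1[C@@]2(C)CCCC(C)(C)[C@@H]2[C@@H](O)C[C@@]1(C)O | intermediate
4 | (13S)-labd-14-ene-6α,8α,13-triyl triacetate | C=C[C@@](C)(OC(C)=O)CC[C@@H]1[C@@]2(C)CCCC(C)(C)[C@@H]2[C@@H](OC(C)=O)C[C@@]1(C)OC(C)=O | intermediate
5 | (13E)-labd-13-ene-6α,8α,15-triyl triacetate | CC(=O)OC/C=C(\C)CC[C@@H]1[C@@]2(C)CCCC(C)(C)[C@@H]2[C@@H](OC(C)=O)C[C@@]1(C)OC(C)=O | intermediate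
6 | (13E)-labd-13-ene-6α,8α,15-triol | OC/C=C(\C)CC[C@@H]1[C@@]2(C)CCCC(C)(C)[C@@H]2[C@@H](O)C[C@@]1(C)O | intermediate
7 | (13E)-6α,8α-dihydroxylabd-13-en-15-al | O=C/C=C(\C)CC[C@@H]1[C@@]2(C)CCCC(C)(C)[C@@H]2[C@@H](O)C[C@@]1(C)O | intermediate
8 | (13E)-6α,8α-bis(triethylsilyloxy)labd-13-en-15-al | O=C/C=C(\C)CC[C@@H]1[C@@]2(C)CCCC(C)(C)[C@@H]2[C@@H](O[Si](CC)(CC)CC)C[C@@]1(C)O[Si](CC)(CC)CC | intermediate
9 | pentane-2,4-dione (acetylacetone) | CC(=O)CC(C)=O | starting material
10 | 3-diazopentane-2,4-dione | CC(=O)C(=[N+]=[N-])C(C)=O | intermediate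
11 | diazoacetone, 1-diazopropan-2-one | CC(=O)C=[N+]=[N-] | intermediate
12 | diethylphosphonoacetic acid, 2-(diethoxyphosphoryl)acetic acid | CCOP(=O)(OCC)CC(=O)O | starting material
13 | Z-enol ester, (Z)-2-hydroxyprop-1-en-1-yl 2-(diethoxyphosphoryl)acetate | C/C(O)=C/OC(=O)CP(=O)(OCC)OCC | intermediate
14 | syn-aldol phosphonate: methyl ketone CH3CO–C5'H(O2CCH2P(O)(OEt)2)–C15H(OH)– on the 13E-alkene of the bis-TES labdane, (15S,5'R), syn | CC(=O)[C@H](OC(=O)CP(=O)(OCC)OCC)[C@@H](O)/C=C(\C)CC[C@@H]1[C@@]2(C)CCCC(C)(C)[C@@H]2[C@@H](O[Si](CC)(CC)CC)C[C@@]1(C)O[Si](CC)(CC)CC | intermediate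
15 | 6α,8α-bis-O-triethylsilyl derivative of the target, (15S,5'S,13E) | CC1=CC(=O)O[C@@H]1[C@@H](O)/C=C(\C)CC[C@@H]1[C@@]2(C)CCCC(C)(C)[C@@H]2[C@@H](O[Si](CC)(CC)CC)C[C@@]1(C)O[Si](CC)(CC)CC | intermediate
16 | target, (5S)-5-[(1S,2E)-1-hydroxy-5-[(1R,2R,4S,4aS,8aS)-2,4-dihydroxy-2,5,5,8a-tetramethyldecahydronaphthalen-1-yl]-3-methylpent-2-en-1-yl]-4-methylfuran-2(5H)-one | CC1=CC(=O)O[C@@H]1[C@@H](O)/C=C(\C)CC[C@@H]1[C@@]2(C)CCCC(C)(C)[C@@H]2[C@@H](O)C[C@@]1(C)O | target

**Totals**
Total step count: 10. Longest linear sequence: 9 steps (steps 1–7, 9, 10); step 8 is a one-step side branch.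

**Steps most likely to fail**

1. Step 9 (proposed new method). What may go wrong: tautomerisation of the enol to the simple O–H insertion ester may outpace its capture by the weakly electrophilic β,β-disubstituted enal; syn/anti or facial control in the aldol event may be poor; the acyl group may migrate to the C15 hydroxyl before olefination. The fallback is a vinylogous Mukaiyama aldol reaction, which is known chemistry; it sets out from 8 and comes back at 15. Commercial 4-methylfuran-2(5H)-one (CC1=CC(=O)OC1) would be O-silylated (TMSOTf, Et3N, CH2Cl2, 0 °C) to 4-methyl-2-(trimethylsilyloxy)furan F1. F1 would add through its C5 to enal 8 under a chiral Lewis acid (Ti(OiPr)4/BINOL, Et2O, −20 °C; BINOL antipode chosen on a model enal). The open transition state of the Lewis-acid mode normally favours the threo adduct, here the 15-O-trimethylsilyl ether of 15 F2. Brief treatment with citric acid in methanol at 0 °C should remove the trimethylsilyl group and give 15, which continues with step 10.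

2. Step 4. What may go wrong: the suprafacial 1,3-acetoxy shift may show low E/Z selectivity because methyl and CH2 differ little in size; Pd(II) may ionise the tertiary allylic acetate and cause elimination to dienes. The fallback sets the alkene geometry by olefination; it sets out from 3, comes back at 8 and replaces steps 3–7. Oxidative cleavage of the vinyl carbinol of 3 (OsO4 cat., excess NaIO4, THF–H2O), which excises C14 and C15, would give 6α,8α-dihydroxy-14,15-dinorlabdan-13-one F3. Silylation (TESOTf, 2,6-lutidine, −78 °C) would give 6α,8α-bis(triethylsilyloxy)-14,15-dinorlabdan-13-one F4. Horner–Wadsworth–Emmons olefination (triethyl phosphonoacetate, NaH, THF) should give mainly ethyl (13E)-6α,8α-bis(triethylsilyloxy)labd-13-en-15-oate F5, whose Z isomer is configurationally stable and separable. DIBAL-H reduction would give (13E)-6α,8α-bis(triethylsilyloxy)labd-13-en-15-ol F6, and MnO2 oxidation would give 8.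

3. Step 7. What may go wrong: the silyl-triflate-activated enal may undergo γ-deprotonation to a silyl dienol ether, with loss of the 13E geometry; silylation of the hindered tertiary 8-OH may be incomplete. The fallback silylates before any carbonyl exists; it sets out from 6, comes back at 8 and replaces steps 6 and 7. Triol 6 would be persilylated (TESOTf, 2,6-lutidine, CH2Cl2, 0 °C) to (13E)-6α,8α,15-tris(triethylsilyloxy)labd-13-ene F7. The primary allylic silyl ether alone would then be converted directly into the aldehyde under Swern conditions ((COCl)2, DMSO, CH2Cl2, −78 → −30 °C; Et3N), the known selective oxidative cleavage of primary triethylsilyl ethers beside secondary and tertiary ones, giving 8.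

**Further compounds**
F1 | step 9 | 4-methyl-2-(trimethylsilyloxy)furan | Cc1coc(O[Si](C)(C)C)c1
F2 | step 9 | 15-O-trimethylsilyl ether of 15 | CC1=CC(=O)O[C@@H]1[C@@H](O[Si](C)(C)C)/C=C(\C)CC[C@@H]1[C@@]2(C)CCCC(C)(C)[C@@H]2[C@@H](O[Si](CC)(CC)CC)C[C@@]1(C)O[Si](CC)(CC)CC
F3 | step 4 | 6α,8α-dihydroxy-14,15-dinorlabdan-13-one | CC(=O)CC[C@@H]1[C@@]2(C)CCCC(C)(C)[C@@H]2[C@@H](O)C[C@@]1(C)O
F4 | step 4 | 6α,8α-bis(triethylsilyloxy)-14,15-dinorlabdan-13-one | CC(=O)CC[C@@H]1[C@@]2(C)CCCC(C)(C)[C@@H]2[C@@H](O[Si](CC)(CC)CC)C[C@@]1(C)O[Si](CC)(CC)CC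
F5 | step 4 | ethyl (13E)-6α,8α-bis(triethylsilyloxy)labd-13-en-15-oate | CCOC(=O)/C=C(\C)CC[C@@H]1[C@@]2(C)CCCC(C)(C)[C@@H]2[C@@H](O[Si](CC)(CC)CC)C[C@@]1(C)O[Si](CC)(CC)CC
F6 | step 4 | (13E)-6α,8α-bis(triethylsilyloxy)labd-13-en-15-ol | OC/C=C(\C)CC[C@@H]1[C@@]2(C)CCCC(C)(C)[C@@H]2[C@@H](O[Si](CC)(CC)CC)C[C@@]1(C)O[Si](CC)(CC)CC
F7 | step 7 | (13E)-6α,8α,15-tris(triethylsilyloxy)labd-13-ene | CC[Si](CC)(CC)OC/C=C(\C)CC[C@@H]1[C@@]2(C)CCCC(C)(C)[C@@H]2[C@@H](O[Si](CC)(CC)CC)C[C@@]1(C)O[Si](CC)(CC)CC
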